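The 14‑membered ring (cembrane numbering: C1 carries the isopropyl group, C3–C4 the oxirane, C9 and C14 the ketones) is closed last across C5–C6, the CH2–CH2 bond beside the fully substituted oxirane carbon C4. One ring‑closing metathesis joins a vinyl group on C4 to the allyl group on C8; diimide then saturates the new alkene. The step exploits the rigid C14(=O)–C1=C2–C3–C4 sector: the E‑enone and the oxirane, whose ring bonds to C2 and C5 are cis, act as a turn, and the hindered, non‑dimerising vinyl on C4 steers metathesis towards cyclisation. The acyclic precursor comes from a Horner–Wadsworth–Emmons union of a citronellal‑derived ketophosphonate with a Sharpless‑derived vinyl epoxy aldehyde.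

Key step: step 17

Assumption: atoms are numbered as in cembranoids (C1 = ring carbon bearing isopropyl, then through C2, the oxirane C3–C4 and on to C14; C18 = methyl on C4, C19 = hydroxymethyl carbon on C8, C20 = methyl on C12). The C5=C6 alkene formed in step 17 may be an E/Z mixture, which is of no consequence because step 18 saturates it.

Step 1
Reactants: 1 (R)-citronellal
Product: 4 (2S,3R)-3,7-dimethyloct-6-ene-1,2-diol, via anilinooxy aldehyde 2 (not isolated), via anilinooxy alcohol 3 (not isolated)
Conditions: nitrosobenzene (1.0 equiv), D-proline (20 mol %), CHCl3, 4 °C; then NaBH4, EtOH, 0 °C; then Zn, AcOH, EtOH, rt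
Reagents that add atoms: nitrosobenzene (O=Nc1ccccc1)
Why: Proline‑catalysed α‑aminoxylation (enamine catalysis), then borohydride reduction and reductive N–O cleavage; the D‑proline enamine should take up the nitroso oxygen on the face that gives the 2S centre (C13 of the target) under catalyst control, while the C12 centre from citronellal is untouched.

Step 2
Reactants: 4 (2S,3R)-3,7-dimethyloct-6-ene-1,2-diol
Product: 5 (2S,3R)-3,7-dimethyl-1,2-bis(triethylsilyloxy)oct-6-ene
Conditions: Et3SiCl (2.5 equiv), imidazole, DMF, 0 °C to rt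
Reagents that add atoms: triethylsilyl chloride (CC[Si](Cl)(CC)CC)
Why: Standard silylation of both hydroxyl groups with a silyl chloride and imidazole; no stereocentre is touched.

Step 3
Reactants: 5 (2S,3R)-3,7-dimethyl-1,2-bis(triethylsilyloxy)oct-6-ene
Product: 7 (4R,5S)-4-methyl-5,6-bis(triethylsilyloxy)hexanal, via secondary ozonide 6 (not isolated)
Conditions: O3, CH2Cl2, −78 °C; then PPh3, −78 °C to rt
Reagents that add atoms: ozone ([O-][O+]=O)
Why: Ozonolysis (Criegee mechanism) of the only C=C bond with reductive work‑up should unveil the C9 aldehyde; the silyl ethers are stable at −78 °C.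

Step 4
Reactants: 8 (R)-4-benzyl-2-oxazolidinone; 9 pent-4-enoyl chloride
Product: 10 (R)-4-benzyl-3-(pent-4-enoyl)oxazolidin-2-one
Conditions: n-BuLi, THF, −78 °C; then 9, −78 to 0 °C
Reagents that add atoms: none
Why: N‑Acylation of the lithiated oxazolidinone by the acid chloride (acyl substitution) should give the imide needed for the auxiliary‑controlled aldol reaction.

Step 5
Reactants: 10 (R)-4-benzyl-3-(pent-4-enoyl)oxazolidin-2-one; 7 (4R,5S)-4-methyl-5,6-bis(triethylsilyloxy)hexanal
Product: 12 (R)-4-benzyl-3-[(2R,3S,6R,7S)-3-hydroxy-6-methyl-2-(prop-2-en-1-yl)-7,8-bis(triethylsilyloxy)octanoyl]oxazolidin-2-one, via dibutylboron Z-enolate 11 (not isolated)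
Conditions: Bu2BOTf, iPr2NEt, CH2Cl2, −78 to 0 °C; then 7, −78 to 0 °C; then pH 7 buffer, MeOH, 30% H2O2, 0 °C
Reagents that add atoms: none
Why: Evans syn‑aldol reaction: the Z‑boron enolate should react through a Zimmerman–Traxler chair on the face opposite the benzyl group of the (R)‑auxiliary, setting C8 (2R in the imide, S in the target) and the transient C9 carbinol (3S) in a syn relationship.

Step 6
Reactants: 12 aldol adduct
Product: 13 (2S,3S,6R,7S)-6-methyl-2-(prop-2-en-1-yl)-7,8-bis(triethylsilyloxy)octane-1,3-diol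
Conditions: LiBH4, MeOH (1.1 equiv), THF, 0 °C
Reagents that add atoms: none
Why: Reductive cleavage of the N‑acyl oxazolidinone by LiBH4 (hydride reduction of the activated imide carbonyl) should give the C19 primary alcohol and return the auxiliary; silyl ethers and the alkene are inert.

Step 7
Reactants: 13 (2S,3S,6R,7S)-6-methyl-2-(prop-2-en-1-yl)-7,8-bis(triethylsilyloxy)octane-1,3-diol
Product: 14 (4S,5S,8R,9S)-4-[(tert-butyldimethylsilyloxy)methyl]-8-methyl-9,10-bis(triethylsilyloxy)dec-1-en-5-ol
Conditions: t-BuMe2SiCl (1.05 equiv), imidazole, CH2Cl2, −20 to 0 °C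
Reagents that add atoms: tert-butyldimethylsilyl chloride (CC(C)(C)[Si](C)(C)Cl)
Why: Selective silylation of the less hindered primary C19 hydroxyl over the secondary C9 hydroxyl at low temperature.

Step 8
Reactants: 14 (4S,5S,8R,9S)-4-[(tert-butyldimethylsilyloxy)methyl]-8-methyl-9,10-bis(triethylsilyloxy)dec-1-en-5-ol
Product: 15 (2S,3R,6S,7S)-7-[(tert-butyldimethylsilyloxy)methyl]-3-methyl-2-(triethylsilyloxy)dec-9-ene-1,6-diol
Conditions: PPTS (10 mol %), MeOH/CH2Cl2 (1:4), −10 °C
Reagents that add atoms: none
Why: Acid‑catalysed methanolysis of silyl ethers follows steric accessibility, so the primary triethylsilyl ether at C14 should be cleaved before the secondary triethylsilyl ether at C13 and the bulkier primary tert‑butyldimethylsilyl ether.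

Step 9
Reactants: 15 (2S,3R,6S,7S)-7-[(tert-butyldimethylsilyloxy)methyl]-3-methyl-2-(triethylsilyloxy)dec-9-ene-1,6-diol
Product: 16 (2S,3R,6S,7S)-7-[(tert-butyldimethylsilyloxy)methyl]-6-hydroxy-3-methyl-2-(triethylsilyloxy)dec-9-enal
Conditions: TEMPO (10 mol %), PhI(OAc)2 (1.2 equiv), CH2Cl2, rt
Reagents that add atoms: none
Why: Oxoammonium (TEMPO) oxidation with PhI(OAc)2 as terminal oxidant is selective for primary over secondary alcohols, so the C14 aldehyde should form while the C9 carbinol is kept.

Step 10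
Reactants: 17 triethyl phosphite; 18 1-bromo-2-methylpropane
Product: 19 diethyl (2-methylpropyl)phosphonate
Conditions: neat, 150 °C, EtBr distilled off
Reagents that add atoms: none
Why: Michaelis–Arbuzov reaction: SN2 alkylation of the phosphite by the primary bromide, then dealkylation of the phosphonium salt by bromide.

Step 11
Reactants: 19 diethyl (2-methylpropyl)phosphonate; 16 (2S,3R,6S,7S)-7-[(tert-butyldimethylsilyloxy)methyl]-6-hydroxy-3-methyl-2-(triethylsilyloxy)dec-9-enal
Product: 21 diethyl [(5S,6R,9S,10S)-10-[(tert-butyldimethylsilyloxy)methyl]-4,9-dihydroxy-2,6-dimethyl-5-(triethylsilyloxy)tridec-12-en-3-yl]phosphonate (mixture at C3 and C4), via lithiated phosphonate 20 (not isolated)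
Conditions: 19 (3.5 equiv), n-BuLi (3.3 equiv), THF, −78 °C; then 16, −78 °C; H2O quench
Reagents that add atoms: none
Why: 1,2‑Addition of the α‑lithiated phosphonate to the aldehyde (the C9 hydroxyl rides along as its lithium alkoxide); the new carbinol and phosphonate‑bearing centres form as a mixture that steps 12 and 16 erase.

Step 12
Reactants: 21 β-hydroxyphosphonate diol
Product: 22 diethyl [(5S,6R,10S)-10-[(tert-butyldimethylsilyloxy)methyl]-2,6-dimethyl-4,9-dioxo-5-(triethylsilyloxy)tridec-12-en-3-yl]phosphonate (C3 epimers)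
Conditions: Dess–Martin periodinane (3 equiv), NaHCO3, CH2Cl2, 0 °C to rt
Reagents that add atoms: none
Why: Dess–Martin oxidation should convert both secondary alcohols into ketones in one operation, giving the β‑ketophosphonate and the C9 ketone under buffered, non‑epimerising conditions.

Step 13
Reactants: 23 (Z)-3-methylpent-2-en-4-yn-1-ol
Product: 24 [(2S,3R)-3-ethynyl-3-methyloxiran-2-yl]methanol
Conditions: Ti(OiPr)4 (0.5 equiv), L-(+)-diethyl tartrate (0.6 equiv), t-BuOOH (2 equiv, in decane), 4 Å molecular sieves, CH2Cl2, −20 °C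
Reagents that add atoms: tert-butyl hydroperoxide (CC(C)(C)OO)
Why: Sharpless asymmetric epoxidation: with L‑(+)‑diethyl tartrate the titanium–tartrate–peroxide complex should deliver oxygen to the face that gives the (2S,3R)‑epoxy alcohol (C3 S and C4 R of the target), and the Z alkene geometry becomes the cis relation of C2 and C5 on the oxirane.

Step 14
Reactants: 24 [(2S,3R)-3-ethynyl-3-methyloxiran-2-yl]methanol
Product: 25 [(2S,3R)-3-ethenyl-3-methyloxiran-2-yl]methanol
Conditions: H2 (1 atm), Pd/CaCO3 poisoned with Pb(OAc)2 (Lindlar catalyst), quinoline, EtOAc, rt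
Reagents that add atoms: none
Why: Lindlar semihydrogenation (syn addition of H2 on poisoned palladium) should stop at the terminal alkene and leave the oxirane untouched.

Step 15
Reactants: 25 [(2S,3R)-3-ethenyl-3-methyloxiran-2-yl]methanol
Product: 26 (2R,3R)-3-ethenyl-3-methyloxirane-2-carbaldehyde
Conditions: Dess–Martin periodinane, NaHCO3, CH2Cl2, 0 °C; used at once as a solution
Reagents that add atoms: none
Why: Dess–Martin oxidation under bicarbonate buffer should give the non‑enolisable epoxy aldehyde without opening the oxirane (the descriptor at C2 changes only because the priorities change).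

Step 16
Reactants: 22 keto β-ketophosphonate; 26 (2R,3R)-3-ethenyl-3-methyloxirane-2-carbaldehyde
Product: 27 (4S,8R,9S,11E)-4-[(tert-butyldimethylsilyloxy)methyl]-12-[(2S,3R)-3-ethenyl-3-methyloxiran-2-yl]-8-methyl-11-(propan-2-yl)-9-(triethylsilyloxy)dodeca-1,11-diene-5,10-dione
Conditions: Ba(OH)2 (activated, 0.8 equiv), THF, rt; then 26 (1.5 equiv), THF/H2O (40:1), 0 °C to rt
Reagents that add atoms: none
Why: Horner–Wadsworth–Emmons olefination with Ba(OH)2 as a mild base: the phosphonate carbanion adds to the reactive epoxy aldehyde and syn‑elimination of phosphate should give the thermodynamically preferred E‑enone (C14 carbonyl trans to C3), so the isopropyl group and C3 end up cis as in the target.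

Step 17
Reactants: 27 acyclic triene-dione
Product: 28 (1E,3S,4R,8S,12R,13S)-19-(tert-butyldimethylsilyloxy)-3,4-epoxy-13-(triethylsilyloxy)cembra-1,5-diene-9,14-dione (5E/5Z mixture)
Conditions: second-generation Grubbs catalyst RuCl2(=CHPh)(H2IMes)(PCy3) (10 mol %, two portions), 1,4-benzoquinone (20 mol %), CH2Cl2 (1 mM), 40 °C
Reagents that add atoms: none
Why: Ring‑closing olefin metathesis (Chauvin mechanism): the ruthenium benzylidene exchanges onto the unhindered allyl terminus (C6), the new alkylidene undergoes intramolecular [2+2] cycloaddition with the C5 vinyl group on the oxirane carbon C4, and cycloreversion of the ruthenacyclobutane releases the C5=C6 cycloalkene while ethene leaves the solution. The closest known reaction type is macrocyclic ring‑closing metathesis between a terminal alkene and a vinyl oxirane or another alkene on a fully substituted allylic carbon. The only ring closed is the 14‑membered carbocycle, formed in one end‑to‑end metathesis of the two terminal vinyl groups; the oxirane is already in place and takes no part. No stereocentre is created, and the C5=C6 geometry is neither controlled nor needed, since step 18 saturates this bond. The step needs cyclisation to outrun oligomerisation and must leave the C1=C2 enone and the oxirane untouched: high dilution, the turn imposed by the E‑enone and the cis oxirane bonds (C1 to C4), the inability of the hindered C4 vinyl group to homodimerise and the inertness of the trisubstituted, electron‑poor C1=C2 bond should secure this. 1,4‑Benzoquinone should suppress ruthenium hydride‑induced migration of the allyl double bond, which would lead to a ring‑contracted product.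

Step 18
Reactants: 28 macrocyclic 1,5-diene
Product: 29 (1E,3S,4R,8S,12R,13S)-19-(tert-butyldimethylsilyloxy)-3,4-epoxy-13-(triethylsilyloxy)cembr-1-ene-9,14-dione
Conditions: KO2CN=NCO2K (excess), AcOH (slow addition), CH2Cl2, rt
Reagents that add atoms: none
Why: Diimide reduction (concerted syn transfer of H2) is strongly sensitive to substitution, so the 1,2‑disubstituted C5=C6 bond should be reduced while the trisubstituted, α‑branched C1=C2 enone bond, the oxirane and the ketones are left.

Step 19
Reactants: 29 bis-silyl ether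
Product: 30 (1E,3S,4R,8S,12R,13S)-3,4-epoxy-13,19-dihydroxycembr-1-ene-9,14-dione (target)
Conditions: HF·pyridine, pyridine, THF, 0 °C to rt
Reagents that add atoms: none
Why: Fluoride‑mediated desilylation under buffered, mildly acidic conditions should remove both silyl ethers without epimerising C8 or C13, without retro‑aldol loss of the C19 hydroxymethyl group and without opening the oxirane.

Compound list
1 | (R)-citronellal | CC(C)=CCC[C@@H](C)CC=O | starting material
2 | (2S,3R)-2-(anilinooxy)-3,7-dimethyloct-6-enal | CC(C)=CCC[C@@H](C)[C@H](ONc1ccccc1)C=O | intermediate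
3 | (2S,3R)-2-(anilinooxy)-3,7-dimethyloct-6-en-1-ol | CC(C)=CCC[C@@H](C)[C@H](ONc1ccccc1)CO | intermediate
4 | (2S,3R)-3,7-dimethyloct-6-ene-1,2-diol | CC(C)=CCC[C@@H](C)[C@H](O)CO | intermediate
5 | (2S,3R)-3,7-dimethyl-1,2-bis(triethylsilyloxy)oct-6-ene | CC(C)=CCC[C@@H](C)[C@H](O[Si](CC)(CC)CC)CO[Si](CC)(CC)CC | intermediate
6 | secondary ozonide (1,2,4-trioxolane) of 5 | CC1(C)OOC(CC[C@@H](C)[C@H](O[Si](CC)(CC)CC)CO[Si](CC)(CC)CC)O1 | intermediate
7 | (4R,5S)-4-methyl-5,6-bis(triethylsilyloxy)hexanal | O=CCC[C@@H](C)[C@H](O[Si](CC)(CC)CC)CO[Si](CC)(CC)CC | intermediate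
8 | (R)-4-benzyl-2-oxazolidinone | O=C1N[C@H](Cc2ccccc2)CO1 | starting material
9 | pent-4-enoyl chloride | C=CCCC(=O)Cl | starting material
10 | (R)-4-benzyl-3-(pent-4-enoyl)oxazolidin-2-one | C=CCCC(=O)N1[C@H](Cc2ccccc2)COC1=O | intermediate
11 | dibutylboron Z-enolate of 10 | C=CC/C=C(\OB(CCCC)CCCC)N1[C@H](Cc2ccccc2)COC1=O | intermediate
12 | (R)-4-benzyl-3-[(2R,3S,6R,7S)-3-hydroxy-6-methyl-2-(prop-2-en-1-yl)-7,8-bis(triethylsilyloxy)octanoyl]oxazolidin-2-one | C=CC[C@@H](C(=O)N1[C@H](Cc2ccccc2)COC1=O)[C@@H](O)CC[C@@H](C)[C@H](O[Si](CC)(CC)CC)CO[Si](CC)(CC)CC | intermediate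
13 | (2S,3S,6R,7S)-6-methyl-2-(prop-2-en-1-yl)-7,8-bis(triethylsilyloxy)octane-1,3-diol | C=CC[C@@H](CO)[C@@H](O)CC[C@@H](C)[C@H](O[Si](CC)(CC)CC)CO[Si](CC)(CC)CC | intermediate
14 | (4S,5S,8R,9S)-4-[(tert-butyldimethylsilyloxy)methyl]-8-methyl-9,10-bis(triethylsilyloxy)dec-1-en-5-ol | C=CC[C@@H](CO[Si](C)(C)C(C)(C)C)[C@@H](O)CC[C@@H](C)[C@H](O[Si](CC)(CC)CC)CO[Si](CC)(CC)CC | intermediate
15 | (2S,3R,6S,7S)-7-[(tert-butyldimethylsilyloxy)methyl]-3-methyl-2-(triethylsilyloxy)dec-9-ene-1,6-diol | C=CC[C@@H](CO[Si](C)(C)C(C)(C)C)[C@@H](O)CC[C@@H](C)[C@H](O[Si](CC)(CC)CC)CO | intermediate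
16 | (2S,3R,6S,7S)-7-[(tert-butyldimethylsilyloxy)methyl]-6-hydroxy-3-methyl-2-(triethylsilyloxy)dec-9-enal | C=CC[C@@H](CO[Si](C)(C)C(C)(C)C)[C@@H](O)CC[C@@H](C)[C@H](O[Si](CC)(CC)CC)C=O | intermediate
17 | triethyl phosphite | CCOP(OCC)OCC | starting material
18 | 1-bromo-2-methylpropane | CC(C)CBr | starting material
19 | diethyl (2-methylpropyl)phosphonate | CCOP(=O)(CC(C)C)OCC | intermediate
20 | diethyl (1-lithio-2-methylpropyl)phosphonate | CCOP(=O)(C([Li])C(C)C)OCC | intermediate
21 | diethyl [(5S,6R,9S,10S)-10-[(tert-butyldimethylsilyloxy)methyl]-4,9-dihydroxy-2,6-dimethyl-5-(triethylsilyloxy)tridec-12-en-3-yl]phosphonate (mixture at C3 and C4) | C=CC[C@@H](CO[Si](C)(C)C(C)(C)C)[C@@H](O)CC[C@@H](C)[C@H](O[Si](CC)(CC)CC)C(O)C(C(C)C)P(=O)(OCC)OCC | intermediate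
22 | diethyl [(5S,6R,10S)-10-[(tert-butyldimethylsilyloxy)methyl]-2,6-dimethyl-4,9-dioxo-5-(triethylsilyloxy)tridec-12-en-3-yl]phosphonate (C3 epimers) | C=CC[C@@H](CO[Si](C)(C)C(C)(C)C)C(=O)CC[C@@H](C)[C@H](O[Si](CC)(CC)CC)C(=O)C(C(C)C)P(=O)(OCC)OCC | intermediate
23 | (Z)-3-methylpent-2-en-4-yn-1-ol | C#C/C(C)=C\CO | starting material
24 | [(2S,3R)-3-ethynyl-3-methyloxiran-2-yl]methanol | OC[C@@H]1O[C@]1(C)C#C | intermediate
25 | [(2S,3R)-3-ethenyl-3-methyloxiran-2-yl]methanol | OC[C@@H]1O[C@]1(C)C=C | intermediate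
26 | (2R,3R)-3-ethenyl-3-methyloxirane-2-carbaldehyde | O=C[C@@H]1O[C@]1(C)C=C | intermediate
27 | (4S,8R,9S,11E)-4-[(tert-butyldimethylsilyloxy)methyl]-12-[(2S,3R)-3-ethenyl-3-methyloxiran-2-yl]-8-methyl-11-(propan-2-yl)-9-(triethylsilyloxy)dodeca-1,11-diene-5,10-dione | C=CC[C@@H](CO[Si](C)(C)C(C)(C)C)C(=O)CC[C@@H](C)[C@H](O[Si](CC)(CC)CC)C(=O)/C(C(C)C)=C/[C@@H]1O[C@]1(C)C=C | intermediate
28 | (1E,3S,4R,8S,12R,13S)-19-(tert-butyldimethylsilyloxy)-3,4-epoxy-13-(triethylsilyloxy)cembra-1,5-diene-9,14-dione (5E/5Z mixture) | CC(C)/C1=C\[C@@H]2O[C@]2(C)C=CC[C@@H](CO[Si](C)(C)C(C)(C)C)C(=O)CC[C@@H](C)[C@H](O[Si](CC)(CC)CC)C1=O | intermediate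
29 | (1E,3S,4R,8S,12R,13S)-19-(tert-butyldimethylsilyloxy)-3,4-epoxy-13-(triethylsilyloxy)cembr-1-ene-9,14-dione | CC(C)/C1=C\[C@@H]2O[C@]2(C)CCC[C@@H](CO[Si](C)(C)C(C)(C)C)C(=O)CC[C@@H](C)[C@H](O[Si](CC)(CC)CC)C1=O | intermediate
30 | (1E,3S,4R,8S,12R,13S)-3,4-epoxy-13,19-dihydroxycembr-1-ene-9,14-dione | CC(C)/C1=C\[C@@H]2O[C@]2(C)CCC[C@@H](CO)C(=O)CC[C@@H](C)[C@H](O)C1=O | target

Total step count: 19.
Longest linear sequence: 14 steps (steps 1, 2, 3, 5, 6, 7, 8, 9, 11, 12, 16, 17, 18, 19).

Steps most likely to fail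

1. Step 17 (ring‑closing metathesis). The hindered vinyl group on the quaternary oxirane carbon may engage too slowly, so that the carbene resting on the allyl terminus is consumed by intermolecular metathesis and oligomers build up. The product is also a cis‑dialkenyl oxirane and should be reduced promptly. The fallback is a relay ring‑closing metathesis, which changes the substrate so that the catalyst is delivered intramolecularly onto C5. It sets out from 24 and 22 and comes back at 28. The acetylide of 24 (dianion, n‑BuLi, THF/DMPU) should be alkylated with 5‑iodopent‑1‑ene to give heptenynyl epoxy alcohol F1. Semihydrogenation (H2, Pd/CaCO3 poisoned with Pb(OAc)2, quinoline) should give (Z)‑heptadienyl epoxy alcohol F2, and Dess–Martin oxidation relay aldehyde F3. Horner–Wadsworth–Emmons coupling of F3 with 22 (Ba(OH)2) should give relay tetraene F4. With the same ruthenium catalyst the carbene should load on the unhindered terminal alkene of the tether, expel cyclopentene and thereby sit on C5, from where closure onto the allyl group gives 28.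

2. Step 16 (Horner–Wadsworth–Emmons olefination). The α‑isopropyl phosphonate carbanion is hindered, so olefination may be sluggish, E selectivity may erode, and prolonged exposure to base may epimerise C8 or C13. The fallback is a reductive aldol–dehydration sequence that generates the C1 enolate regiospecifically without phosphorus. It sets out from 16 and 26 and comes back at 27. Addition of (2‑methylprop‑1‑en‑1‑yl)magnesium bromide to 16 should give allylic alcohol diol F5, and Dess–Martin oxidation the β,β‑dimethyl enone diketone F6. Conjugate reduction of the s‑cis enone with catecholborane (THF, rt) should give the boron enolate at C14–C1 only. Its aldol addition to 26 should give β‑hydroxy ketone F7. Mesylation (MsCl, Et3N) and elimination with DBU (E1cB, thermodynamic control) should give E‑enone 27.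

3. Step 18 (diimide reduction). Diimide may also reduce the C1=C2 enone bond, or may reduce the C5=C6 bond next to the quaternary carbon incompletely. The fallback replaces stoichiometric hydrogen transfer by homogeneous metal‑catalysed hydrogenation, whose selectivity rests on alkene coordination. It sets out from 28 and comes back at 29: H2 (1 atm) with RhCl(PPh3)3 in benzene/EtOH should saturate the accessible disubstituted alkene and leave the trisubstituted enone and the oxirane. This fallback makes no new compound (F0).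

Further compounds
F1 | step 17 | [(2S,3R)-3-(hept-6-en-1-yn-1-yl)-3-methyloxiran-2-yl]methanol | OC[C@@H]1O[C@]1(C)C#CCCCC=C
F2 | step 17 | [(2S,3R)-3-[(1Z)-hepta-1,6-dien-1-yl]-3-methyloxiran-2-yl]methanol | OC[C@@H]1O[C@]1(C)/C=C\CCCC=C
F3 | step 17 | (2R,3R)-3-[(1Z)-hepta-1,6-dien-1-yl]-3-methyloxirane-2-carbaldehyde | O=C[C@@H]1O[C@]1(C)/C=C\CCCC=C
F4 | step 17 | relay tetraene: analogue of 27 with a (1Z)-hepta-1,6-dien-1-yl group in place of the ethenyl group on the oxirane | C=CC[C@@H](CO[Si](C)(C)C(C)(C)C)C(=O)CC[C@@H](C)[C@H](O[Si](CC)(CC)CC)C(=O)/C(C(C)C)=C/[C@@H]1O[C@]1(C)/C=C\CCCC=C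
F5 | step 16 | (5S,6R,9S,10S)-10-[(tert-butyldimethylsilyloxy)methyl]-2,6-dimethyl-5-(triethylsilyloxy)trideca-2,12-diene-4,9-diol (mixture at C4) | C=CC[C@@H](CO[Si](C)(C)C(C)(C)C)[C@@H](O)CC[C@@H](C)[C@H](O[Si](CC)(CC)CC)C(O)C=C(C)C
F6 | step 16 | (5S,6R,10S)-10-[(tert-butyldimethylsilyloxy)methyl]-2,6-dimethyl-5-(triethylsilyloxy)trideca-2,12-diene-4,9-dione | C=CC[C@@H](CO[Si](C)(C)C(C)(C)C)C(=O)CC[C@@H](C)[C@H](O[Si](CC)(CC)CC)C(=O)C=C(C)C
F7 | step 16 | β-hydroxy ketone: aldol adduct of the C1 enolate of F6 with 26 (mixture at C1 and C2) | C=CC[C@@H](CO[Si](C)(C)C(C)(C)C)C(=O)CC[C@@H](C)[C@H](O[Si](CC)(CC)CC)C(=O)C(C(C)C)C(O)[C@@H]1O[C@]1(C)C=C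
F0 | step 18 | none | none
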